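**Retrosynthetic overview**
1. Target 27 comes from O-methylation of hydroxy-methoxy-quinone 26, and 26 from N-desulfonylation, O-desilylation and air oxidation of the hexasubstituted phenol 24, which already carries all six ring substituents at the hydroquinone oxidation level.
2. Key disconnection: the central ring of 24 is closed by a Danheiser benzannulation of 4-siloxycyclobutenone 14 with siloxyalkyne 19. The two alkyne carbons are inserted into the C(=O)–C(OMe) bond of 14: the siloxy-bearing alkyne carbon (a quinone C=O in 27) bonds to the methoxy-bearing ring carbon, and the indolyl-bearing alkyne carbon bonds to the former cyclobutenone carbonyl carbon (a C–OMe in 27).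
3. Enabling feature: the fully substituted quinone ring, whose six carbons follow the order C(indolyl), C(OMe), C(=O), C(indolyl), C(OMe), C(=O). One C(=O)–C(indolyl) pair is an ynol ether in disguise; the other four carbons, C(OMe)=C(indolyl)–C(=O) plus the second C(OMe), carry the oxygen pattern of a squaric acid-derived cyclobutenone.
4. Both halves come from 3-iodoindole 8 (indole, C2 reverse prenylation, C3 iodination, N-sulfonylation): 14 by addition of the 3-lithioindole to reduced, silylated dimethyl squarate and acid transposition; 19 by Sonogashira coupling, acetylide oxidation to the ynolate and O-silylation.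
5. Ring order: the indole rings and the squarate four-membered ring are bought; the cyclobutenone ring is a temporary ring that is opened in step 11, where the six-membered ring is closed last.

Key step: step 11

Remark: the target has no stereocentre and its two indolyl–quinone axes are not configurationally defined, so intermediates with such axes are taken as converging rotamer mixtures; compounds 10, 11, 13, 14, 21 and 23 are racemic or diastereomeric mixtures whose stereocentres are erased in step 11.

Step 1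
Reactants: 1 3-methylbuta-1,2-diene; 2 9-borabicyclo[3.3.1]nonane (9-BBN)
Product: 3 B-(3-methylbut-2-en-1-yl)-9-borabicyclo[3.3.1]nonane (prenyl-9-BBN), used as its THF solution
Conditions: 9-BBN (0.5 M in THF), 0 °C → rt
Reagents that add atoms: none
Why: Hydroboration of the allene places boron on the unsubstituted terminal carbon and should give the allylic (prenyl) borane.

Step 2
Reactants: 4 indole; 3 prenyl-9-BBN
Product: 6 2-(2-methylbut-3-en-2-yl)-1H-indole, via 3-chloro-3H-indole 5 (not isolated)
Conditions: t-BuOCl, Et3N, THF, −78 °C; then 3, −78 °C → rt; aq. K2CO3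
Reagents that add atoms: none
Why: Chlorination gives the electrophilic 3-chloroindolenine, whose C=N bond is allylated at C2 by the prenylborane through a six-membered allylboration transition state with allyl transposition (hence the 1,1-dimethylallyl group), and loss of HCl restores the indole.

Step 3
Reactants: 6 2-(2-methylbut-3-en-2-yl)-1H-indole
Product: 7 3-iodo-2-(2-methylbut-3-en-2-yl)-1H-indole
Conditions: I2, KOH, DMF, rt, dark; used crude
Reagents that add atoms: iodine, II
Why: Electrophilic aromatic iodination should occur at C3, the most nucleophilic free position of the 2-substituted indole.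

Step 4
Reactants: 7 3-iodo-2-(2-methylbut-3-en-2-yl)-1H-indole
Product: 8 3-iodo-2-(2-methylbut-3-en-2-yl)-1-(phenylsulfonyl)-1H-indole
Conditions: NaH, DMF, 0 °C; PhSO2Cl, 0 °C → rt
Reagents that add atoms: benzenesulfonyl chloride, O=S(=O)(Cl)c1ccccc1
Why: N-Sulfonylation of the sodium indolide is a standard sulfonamide formation that masks the N–H for the organolithium steps and stabilises the sensitive 3-iodoindole.

Step 5
Reactants: 9 dimethyl squarate (3,4-dimethoxycyclobut-3-ene-1,2-dione)
Product: 10 4-hydroxy-2,3-dimethoxycyclobut-2-en-1-one (racemic)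
Conditions: LiAlH(O-t-Bu)3, THF, −78 → −20 °C; pH 7 buffer
Reagents that add atoms: none
Why: The bulky hydride should reduce one of the two equivalent carbonyls chemoselectively, because the product is a less electrophilic vinylogous ester; the new stereocentre forms as a racemate and is erased in step 11.

Step 6
Reactants: 10 4-hydroxy-2,3-dimethoxycyclobut-2-en-1-one
Product: 11 4-[(tert-butyldimethylsilyl)oxy]-2,3-dimethoxycyclobut-2-en-1-one (racemic)
Conditions: TBSOTf, 2,6-lutidine, CH2Cl2, −78 °C
Reagents that add atoms: tert-butyldimethylsilyl trifluoromethanesulfonate, CC(C)(C)[Si](C)(C)OS(=O)(=O)C(F)(F)F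
Why: Silyl ether formation with the silyl triflate at low temperature under non-acidic conditions should protect the acid-labile α-hydroxy ketone.

Step 7
Reactants: 8 3-iodo-2-(2-methylbut-3-en-2-yl)-1-(phenylsulfonyl)-1H-indole; 11 4-[(tert-butyldimethylsilyl)oxy]-2,3-dimethoxycyclobut-2-en-1-one
Product: 14 4-[(tert-butyldimethylsilyl)oxy]-2-methoxy-3-[2-(2-methylbut-3-en-2-yl)-1-(phenylsulfonyl)-1H-indol-3-yl]cyclobut-2-en-1-one (racemic), via 3-lithioindole 12 (not isolated), via tertiary carbinol 13 (not isolated)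
Conditions: t-BuLi (2 equiv), THF, −100 → −78 °C; then 11, −78 °C; then 1 M HCl, THF, 0 °C
Reagents that add atoms: water, O
Why: Iodine–lithium exchange gives the 3-lithioindole, which adds to the cyclobutenone carbonyl, and dilute acid ionises the tertiary allylic alcohol and hydrolyses the methoxy-stabilised cation with allylic transposition (Stork–Danheiser-type route from 3-alkoxycyclobutenones to 3-substituted cyclobutenones); direct conjugate addition–elimination would give the same product.

Step 8
Reactants: 8 3-iodo-2-(2-methylbut-3-en-2-yl)-1-(phenylsulfonyl)-1H-indole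
Product: 15 2-(2-methylbut-3-en-2-yl)-1-(phenylsulfonyl)-3-[(trimethylsilyl)ethynyl]-1H-indole
Conditions: HC≡CSiMe3, PdCl2(PPh3)2 (cat.), CuI (cat.), Et3N, THF, 50 °C
Reagents that add atoms: ethynyltrimethylsilane, C#C[Si](C)(C)C
Why: Sonogashira coupling of the aryl iodide with the slim terminal alkyne should tolerate the neighbouring tert-alkyl group, and fast transmetalation from the copper acetylide should outrun insertion of the nearby vinyl group.

Step 9
Reactants: 15 2-(2-methylbut-3-en-2-yl)-1-(phenylsulfonyl)-3-[(trimethylsilyl)ethynyl]-1H-indole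
Product: 16 3-ethynyl-2-(2-methylbut-3-en-2-yl)-1-(phenylsulfonyl)-1H-indole
Conditions: K2CO3 (cat.), MeOH–THF, 0 °C → rt, short reaction time
Reagents that add atoms: none
Why: Methoxide-catalysed methanolysis of the alkynyl C–Si bond is fast enough at or below room temperature to leave the N-sulfonyl group in place.

Step 10
Reactants: 16 3-ethynyl-2-(2-methylbut-3-en-2-yl)-1-(phenylsulfonyl)-1H-indole
Product: 19 2-(2-methylbut-3-en-2-yl)-1-(phenylsulfonyl)-3-{[(triisopropylsilyl)oxy]ethynyl}-1H-indole, via lithium acetylide 17 (not isolated), via lithium ynolate 18 (not isolated)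
Conditions: LiN(SiMe3)2, THF, −78 °C; t-BuOOLi (from t-BuOOH and LiN(SiMe3)2), −78 → 0 °C; then i-Pr3SiOTf, −78 → 0 °C
Reagents that add atoms: tert-butyl hydroperoxide, CC(C)(C)OO; triisopropylsilyl trifluoromethanesulfonate, CC(C)[Si](OS(=O)(=O)C(F)(F)F)(C(C)C)C(C)C
Why: The lithium acetylide is oxidised at carbon by lithium tert-butyl peroxide (electrophilic oxygen transfer) to the lithium ynolate, which the bulky silyl triflate should trap on oxygen, a known entry to siloxyalkynes from terminal alkynes.

Step 11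
Reactants: 14 4-[(tert-butyldimethylsilyl)oxy]-2-methoxy-3-[2-(2-methylbut-3-en-2-yl)-1-(phenylsulfonyl)-1H-indol-3-yl]cyclobut-2-en-1-one; 19 2-(2-methylbut-3-en-2-yl)-1-(phenylsulfonyl)-3-{[(triisopropylsilyl)oxy]ethynyl}-1H-indole
Product: 24 2-[(tert-butyldimethylsilyl)oxy]-4-methoxy-3,6-bis[2-(2-methylbut-3-en-2-yl)-1-(phenylsulfonyl)-1H-indol-3-yl]-5-[(triisopropylsilyl)oxy]phenol, via vinylketene 20 (not isolated), via vinylcyclobutenone 21 (not isolated), via dienylketene 22 (not isolated), via cyclohexadienone 23 (not isolated)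
Conditions: 19 (1.3 equiv), degassed toluene, 100 °C, sealed tube, Ar
Reagents that add atoms: none
Why: Heating should open 14 by 4π electrocyclic cleavage of its C(=O)–CH(OSi) bond (siloxy group rotating outward) to vinylketene 20, whose ketene C=C undergoes a regioselective [2+2] cycloaddition with siloxyalkyne 19 to give vinylcyclobutenone 21; a second 4π opening gives dienylketene 22, 6π electrocyclisation gives cyclohexadienone 23, and tautomerisation gives phenol 24. The closest known reaction is the Danheiser benzannulation of cyclobutenones with siloxyalkynes, which gives resorcinol monosilyl ethers by this cascade. The one ring that remains, the benzene ring, is closed by thermal disrotatory 6π electrocyclisation of 22, while the four-membered rings of 14 and 21 are opened by 4π electrocyclic cleavage; the two new bonds between the halves (ketene carbonyl carbon to the indolyl-bearing alkyne carbon, methoxy-bearing ketene carbon to the siloxy-bearing alkyne carbon) are made in the [2+2] event. No stereocentre is created, since the CH(OSi) centre of 14 and the quaternary centre of 21 are erased on aromatisation. The step needs the regiochemistry of the [2+2] event and closure to the carbocycle only: the first is secured by the polarisation of the ynol ether, whose oxygen makes the indolyl-bearing carbon the nucleophile for the electrophilic ketene carbon. The second is secured by the tert-alkyl groups at C2 of both indoles, which block electrocyclisation onto the indole, and by the N-sulfonyl groups, which keep the nitrogens from acylation by the ketenes.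

Step 12
Reactants: 24 2-[(tert-butyldimethylsilyl)oxy]-4-methoxy-3,6-bis[2-(2-methylbut-3-en-2-yl)-1-(phenylsulfonyl)-1H-indol-3-yl]-5-[(triisopropylsilyl)oxy]phenol
Product: 26 2-hydroxy-5-methoxy-3,6-bis[2-(2-methylbut-3-en-2-yl)-1H-indol-3-yl]cyclohexa-2,5-diene-1,4-dione, via benzenetriol 25 (not isolated)
Conditions: Mg turnings, MeOH–THF, rt, sonication, Ar; then Bu4NF, THF, rt; then air, aq. NH4Cl
Reagents that add atoms: none
Why: Magnesium in methanol should cleave both N–S bonds by single-electron reduction (giving sulfinate, which cannot sulfonylate the phenoxides), fluoride removes both aryl silyl ethers, and air oxidises the para-dihydroxy pair of the electron-rich 1,2,4-trihydroxybenzene to the hydroxy-para-quinone.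

Step 13
Reactants: 26 2-hydroxy-5-methoxy-3,6-bis[2-(2-methylbut-3-en-2-yl)-1H-indol-3-yl]cyclohexa-2,5-diene-1,4-dione
Product: 27 2,5-dimethoxy-3,6-bis[2-(2-methylbut-3-en-2-yl)-1H-indol-3-yl]cyclohexa-2,5-diene-1,4-dione (target)
Conditions: Me3SiCHN2, MeOH–CH2Cl2, 0 °C → rt
Reagents that add atoms: (trimethylsilyl)diazomethane, C[Si](C)(C)C=[N+]=[N-]
Why: The vinylogous carboxylic acid OH of the hydroxyquinone protonates the diazoalkane and should be O-methylated (diazomethane-type methylation) to the para-quinone methyl ether, while the indole N–H groups are not acidic enough to react.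

**Compound list**
1 | 3-methylbuta-1,2-diene | C=C=C(C)C | starting material
2 | 9-borabicyclo[3.3.1]nonane (9-BBN) | [H]B1C2CCCC1CCC2 | starting material
3 | B-(3-methylbut-2-en-1-yl)-9-borabicyclo[3.3.1]nonane | CC(C)=CCB1C2CCCC1CCC2 | intermediate
4 | indole | c1ccc2[nH]ccc2c1 | starting material
5 | 3-chloro-3H-indole (not isolated) | ClC1C=Nc2ccccc12 | intermediate
6 | 2-(2-methylbut-3-en-2-yl)-1H-indole | C=CC(C)(C)c1cc2ccccc2[nH]1 | intermediate
7 | 3-iodo-2-(2-methylbut-3-en-2-yl)-1H-indole | C=CC(C)(C)c1[nH]c2ccccc2c1I | intermediate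
8 | 3-iodo-2-(2-methylbut-3-en-2-yl)-1-(phenylsulfonyl)-1H-indole | C=CC(C)(C)c1n(S(=O)(=O)c2ccccc2)c2ccccc2c1I | intermediate
9 | dimethyl squarate | COC1=C(OC)C(=O)C1=O | starting material
10 | 4-hydroxy-2,3-dimethoxycyclobut-2-en-1-one (racemic) | COC1=C(OC)C(O)C1=O | intermediate
11 | 4-[(tert-butyldimethylsilyl)oxy]-2,3-dimethoxycyclobut-2-en-1-one (racemic) | COC1=C(OC)C(O[Si](C)(C)C(C)(C)C)C1=O | intermediate
12 | 3-lithio-2-(2-methylbut-3-en-2-yl)-1-(phenylsulfonyl)-1H-indole (not isolated) | [Li]c1c(C(C)(C)C=C)n(S(=O)(=O)c2ccccc2)c2ccccc12 | intermediate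
13 | 4-[(tert-butyldimethylsilyl)oxy]-2,3-dimethoxy-1-[2-(2-methylbut-3-en-2-yl)-1-(phenylsulfonyl)-1H-indol-3-yl]cyclobut-2-en-1-ol (diastereomer mixture, not isolated) | COC1=C(OC)C(O)(c2c(C(C)(C)C=C)n(S(=O)(=O)c3ccccc3)c3ccccc23)C1O[Si](C)(C)C(C)(C)C | intermediate
14 | 4-[(tert-butyldimethylsilyl)oxy]-2-methoxy-3-[2-(2-methylbut-3-en-2-yl)-1-(phenylsulfonyl)-1H-indol-3-yl]cyclobut-2-en-1-one (racemic) | COC1=C(c2c(C(C)(C)C=C)n(S(=O)(=O)c3ccccc3)c3ccccc23)C(O[Si](C)(C)C(C)(C)C)C1=O | intermediate
15 | 2-(2-methylbut-3-en-2-yl)-1-(phenylsulfonyl)-3-[(trimethylsilyl)ethynyl]-1H-indole | C=CC(C)(C)c1n(S(=O)(=O)c2ccccc2)c2ccccc2c1C#C[Si](C)(C)C | intermediate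
16 | 3-ethynyl-2-(2-methylbut-3-en-2-yl)-1-(phenylsulfonyl)-1H-indole | C=CC(C)(C)c1n(S(=O)(=O)c2ccccc2)c2ccccc2c1C#C | intermediate
17 | lithium acetylide of 16 (not isolated) | C=CC(C)(C)c1n(S(=O)(=O)c2ccccc2)c2ccccc2c1C#C[Li] | intermediate
18 | lithium 2-[2-(2-methylbut-3-en-2-yl)-1-(phenylsulfonyl)-1H-indol-3-yl]ethynolate (not isolated) | C=CC(C)(C)c1n(S(=O)(=O)c2ccccc2)c2ccccc2c1C#C[O-].[Li+] | intermediate
19 | 2-(2-methylbut-3-en-2-yl)-1-(phenylsulfonyl)-3-{[(triisopropylsilyl)oxy]ethynyl}-1H-indole | C=CC(C)(C)c1n(S(=O)(=O)c2ccccc2)c2ccccc2c1C#CO[Si](C(C)C)(C(C)C)C(C)C | intermediate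
20 | (E)-4-[(tert-butyldimethylsilyl)oxy]-2-methoxy-3-(indolyl)buta-1,3-dien-1-one, the vinylketene from 14 (not isolated) | O=C=C(OC)/C(c1c(C(C)(C)C=C)n(S(=O)(=O)c2ccccc2)c2ccccc12)=C/O[Si](C)(C)C(C)(C)C | intermediate
21 | 4-[(E)-2-(silyloxy)-1-(indolyl)vinyl]-4-methoxy-2-(indolyl)-3-[(triisopropylsilyl)oxy]cyclobut-2-en-1-one, the [2+2] adduct (racemic, not isolated) | O=C1C(c2c(C(C)(C)C=C)n(S(=O)(=O)c3ccccc3)c3ccccc23)=C(O[Si](C(C)C)(C(C)C)C(C)C)C1(OC)/C(c1c(C(C)(C)C=C)n(S(=O)(=O)c2ccccc2)c2ccccc12)=C/O[Si](C)(C)C(C)(C)C | intermediate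
22 | (3Z,5E)-dienylketene from ring opening of 21 (not isolated) | O=C=C(c1c(C(C)(C)C=C)n(S(=O)(=O)c2ccccc2)c2ccccc12)/C(O[Si](C(C)C)(C(C)C)C(C)C)=C(OC)\C(c1c(C(C)(C)C=C)n(S(=O)(=O)c2ccccc2)c2ccccc12)=C\O[Si](C)(C)C(C)(C)C | intermediate
23 | 6-[(tert-butyldimethylsilyl)oxy]-4-methoxy-2,5-bis(indolyl)-3-[(triisopropylsilyl)oxy]cyclohexa-2,4-dien-1-one (racemic, not isolated) | O=C1C(c2c(C(C)(C)C=C)n(S(=O)(=O)c3ccccc3)c3ccccc23)=C(O[Si](C(C)C)(C(C)C)C(C)C)C(OC)=C(c2c(C(C)(C)C=C)n(S(=O)(=O)c3ccccc3)c3ccccc23)C1O[Si](C)(C)C(C)(C)C | intermediate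
24 | 2-[(tert-butyldimethylsilyl)oxy]-4-methoxy-3,6-bis[2-(2-methylbut-3-en-2-yl)-1-(phenylsulfonyl)-1H-indol-3-yl]-5-[(triisopropylsilyl)oxy]phenol | Oc1c(-c2c(C(C)(C)C=C)n(S(=O)(=O)c3ccccc3)c3ccccc23)c(O[Si](C(C)C)(C(C)C)C(C)C)c(OC)c(-c2c(C(C)(C)C=C)n(S(=O)(=O)c3ccccc3)c3ccccc23)c1O[Si](C)(C)C(C)(C)C | intermediate
25 | 5-methoxy-3,6-bis[2-(2-methylbut-3-en-2-yl)-1H-indol-3-yl]benzene-1,2,4-triol (not isolated) | Oc1c(-c2c(C(C)(C)C=C)[nH]c3ccccc23)c(O)c(OC)c(-c2c(C(C)(C)C=C)[nH]c3ccccc23)c1O | intermediate
26 | 2-hydroxy-5-methoxy-3,6-bis[2-(2-methylbut-3-en-2-yl)-1H-indol-3-yl]cyclohexa-2,5-diene-1,4-dione | COC1=C(c2c(C(C)(C)C=C)[nH]c3ccccc23)C(=O)C(O)=C(c2c(C(C)(C)C=C)[nH]c3ccccc23)C1=O | intermediate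
27 | 2,5-dimethoxy-3,6-bis[2-(2-methylbut-3-en-2-yl)-1H-indol-3-yl]cyclohexa-2,5-diene-1,4-dione | C=CC(C)(C)c1[nH]c2ccccc2c1C1=C(OC)C(=O)C(c2c(C(C)(C)C=C)[nH]c3ccccc23)=C(OC)C1=O | target

**Step count and risks**
Total step count: 13. Longest linear sequence: 10 steps (steps 1, 2, 3, 4, 8, 9, 10, 11, 12, 13).

Steps most likely to fail:

Step 11. The bimolecular [2+2] event between the vinylketene and the siloxyalkyne, both flanked by 2-tert-alkylindolyl groups, may be slower than thermal decay of the siloxyalkyne or than acylation of the product phenol by the ketene, so the cascade may stall before ring closure. The fallback gives up the annulation and sets out from compound 6. Two equivalents of 6 would be added to 2,5-dichloro-1,4-benzoquinone by acid-promoted conjugate addition of indole C3 (HCl, THF), each addition followed by re-oxidation of the hydroquinone with DDQ, to give 2,5-dichloro-3,6-bis[2-(2-methylbut-3-en-2-yl)-1H-indol-3-yl]cyclohexa-2,5-diene-1,4-dione F1. Both vinylogous acyl chlorides would then be replaced by methoxide through addition–elimination (NaOMe, MeOH), which comes back to the route at compound 27.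

Step 7. Addition of the hindered 3-lithioindole to the deactivated vinylogous-ester carbonyl of 11 may be slow, so that the aryllithium fragments on warming or the cyclobutenoxide ring-opens before the quench. The fallback reverses the order and sets out from compounds 8 and 9. The aryllithium 12 would be added to the far more electrophilic dimethyl squarate 9 to give 4-hydroxy-2,3-dimethoxy-4-[2-(2-methylbut-3-en-2-yl)-1-(phenylsulfonyl)-1H-indol-3-yl]cyclobut-2-en-1-one F2. Luche reduction of the remaining carbonyl (NaBH4, CeCl3·7H2O, MeOH) would give 2,3-dimethoxy-1-[2-(2-methylbut-3-en-2-yl)-1-(phenylsulfonyl)-1H-indol-3-yl]cyclobut-2-ene-1,4-diol F3. Dilute acid would ionise the tertiary hydroxyl selectively and transpose to 4-hydroxy-2-methoxy-3-[2-(2-methylbut-3-en-2-yl)-1-(phenylsulfonyl)-1H-indol-3-yl]cyclobut-2-en-1-one F4. Silylation (TBSOTf, 2,6-lutidine) comes back to the route at compound 14.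

Step 12. Reductive cleavage of the two hindered sulfonamides may be incomplete, or the electron-rich triol may be over-oxidised during the aerobic stage. The fallback sets out from compound 24 and removes the sulfonyl groups last. Fluoride alone at room temperature (Bu4NF, THF) followed by air would give 2-hydroxy-5-methoxy-3,6-bis[2-(2-methylbut-3-en-2-yl)-1-(phenylsulfonyl)-1H-indol-3-yl]cyclohexa-2,5-diene-1,4-dione F5. Methylation with Me3SiCHN2 would give 2,5-dimethoxy-3,6-bis[2-(2-methylbut-3-en-2-yl)-1-(phenylsulfonyl)-1H-indol-3-yl]cyclohexa-2,5-diene-1,4-dione F6. Both N–S bonds would then be cleaved by methoxide (Cs2CO3, MeOH–THF), whose attack on the dimethoxyquinone is degenerate, which comes back to the route at compound 27.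

Further compounds
F1 | step 11 | 2,5-dichloro-3,6-bis[2-(2-methylbut-3-en-2-yl)-1H-indol-3-yl]cyclohexa-2,5-diene-1,4-dione | C=CC(C)(C)c1[nH]c2ccccc2c1C1=C(Cl)C(=O)C(c2c(C(C)(C)C=C)[nH]c3ccccc23)=C(Cl)C1=O
F2 | step 7 | 4-hydroxy-2,3-dimethoxy-4-[2-(2-methylbut-3-en-2-yl)-1-(phenylsulfonyl)-1H-indol-3-yl]cyclobut-2-en-1-one | COC1=C(OC)C(O)(c2c(C(C)(C)C=C)n(S(=O)(=O)c3ccccc3)c3ccccc23)C1=O
F3 | step 7 | 2,3-dimethoxy-1-[2-(2-methylbut-3-en-2-yl)-1-(phenylsulfonyl)-1H-indol-3-yl]cyclobut-2-ene-1,4-diol | COC1=C(OC)C(O)(c2c(C(C)(C)C=C)n(S(=O)(=O)c3ccccc3)c3ccccc23)C1O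
F4 | step 7 | 4-hydroxy-2-methoxy-3-[2-(2-methylbut-3-en-2-yl)-1-(phenylsulfonyl)-1H-indol-3-yl]cyclobut-2-en-1-one | COC1=C(c2c(C(C)(C)C=C)n(S(=O)(=O)c3ccccc3)c3ccccc23)C(O)C1=O
F5 | step 12 | 2-hydroxy-5-methoxy-3,6-bis[2-(2-methylbut-3-en-2-yl)-1-(phenylsulfonyl)-1H-indol-3-yl]cyclohexa-2,5-diene-1,4-dione | COC1=C(c2c(C(C)(C)C=C)n(S(=O)(=O)c3ccccc3)c3ccccc23)C(=O)C(O)=C(c2c(C(C)(C)C=C)n(S(=O)(=O)c3ccccc3)c3ccccc23)C1=O
F6 | step 12 | 2,5-dimethoxy-3,6-bis[2-(2-methylbut-3-en-2-yl)-1-(phenylsulfonyl)-1H-indol-3-yl]cyclohexa-2,5-diene-1,4-dione | COC1=C(c2c(C(C)(C)C=C)n(S(=O)(=O)c3ccccc3)c3ccccc23)C(=O)C(OC)=C(c2c(C(C)(C)C=C)n(S(=O)(=O)c3ccccc3)c3ccccc23)C1=O
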